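**Retrosynthetic overview**

Numbering in each benzene ring: C1 carries the CH2N carbon, C2, C5 and C6 carry bromine, C3 and C4 carry the hydroxyls. The target has no stereocentre.
- The strategy rests on this feature: the adjacent pair C3/C4 bears the two oxygens and the adjacent pair C1/C6 bears the one-carbon side chain and a bromine. That is the pattern of a 2,3-dioxygenated butadiene (C2–C3–C4–C5) joined to a 3-bromopropiolate (C1 and C6).
- Both benzylic C–N bonds are cut first: the urea comes from urea and two molecules of 2,3,6-tribromo-4,5-dihydroxybenzyl alcohol, which comes from the methyl ester by hydride reduction.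
- The bromines on C2 and C5 are put in by bromination of the free catechol, where these are the only open ring positions and each is ortho to a hydroxyl.
- The benzene ring, the only ring that is built, comes from a 1,4-cyclohexadiene by dehydrogenation. That diene comes from a [4+2] cycloaddition of 2,3-bis(trimethylsilyloxy)butadiene with methyl 3-bromopropiolate, which forms C1–C2 and C5–C6.
- The diene is made from biacetyl and the bromoalkyne from methyl propiolate, one step each.

Key step: step 3

**Route**

Step 1
Reactants: 1 butane-2,3-dione
Product: 2 2,3-bis(trimethylsilyloxy)buta-1,3-diene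
Conditions: TMSOTf (2.1 equiv), Et3N (2.4 equiv), Et2O, 0 °C to rt; decant from the ammonium salt, distil under reduced pressure
Reagents that add atoms: trimethylsilyl trifluoromethanesulfonate, C[Si](C)(C)OS(=O)(=O)C(F)(F)F
Why: Soft enolisation of a 1,2-diketone, in which the silyl triflate activates each carbonyl oxygen and triethylamine removes a proton from the adjacent methyl group, should give the cross-conjugated bis(silyl enol ether) by double O-silylation, a standard preparation of 2-silyloxydienes.

Step 2
Reactants: 3 methyl propiolate
Product: 4 methyl 3-bromopropiolate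
Conditions: NBS (1.1 equiv), AgNO3 (0.1 equiv), acetone, rt, dark; filter, concentrate, short-path distillation under reduced pressure (lachrymator)
Reagents that add atoms: N-bromosuccinimide, O=C1CCC(=O)N1Br
Why: Electrophilic bromination of a terminal alkyne through its silver acetylide, formed with catalytic AgNO3 and brominated by NBS, is the standard preparation of 1-bromoalkynes and leaves the ester untouched.

Step 3
Reactants: 2 2,3-bis(trimethylsilyloxy)buta-1,3-diene; 4 methyl 3-bromopropiolate
Product: 5 methyl 2-bromo-4,5-bis(trimethylsilyloxy)cyclohexa-1,4-diene-1-carboxylate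
Conditions: 2 (1.2 equiv), 4 (1.0 equiv), BHT (1 mol%), toluene, 80 °C, sealed vessel under argon; concentrate and use crude
Reagents that add atoms: none
Why: A thermal normal-demand Diels–Alder reaction: the two siloxy groups raise the HOMO of the diene, the ester and the bromine lower the LUMO of the alkyne, and a concerted suprafacial [4+2] through the s-cis diene forms the C1–C2 and C5–C6 bonds at once. The closest known reactions are the cycloadditions of 2,3-bis(silyloxy)butadienes with acetylenic esters and of 3-bromopropiolates with furan or cyclopentadiene. The one ring is closed by intermolecular [4+2] cycloaddition, which delivers the six-membered carbocycle as a 1,4-cyclohexadiene already carrying the ester carbon on C1, bromine on C6 and the oxygens on C3 and C4. No stereocentre is formed. Only chemoselectivity is needed, namely one cycloaddition in place of silyl transfer, bromine transfer or conjugate addition of the enol ether to the bromoalkyne, and the neutral, acid-free thermal conditions should secure it because those ionic paths need Lewis or Brønsted acid activation. Regiochemistry is not an issue since the diene is C2-symmetric, and the adduct cannot react again because both of its alkenes are tetrasubstituted.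

Step 4
Reactants: 5 methyl 2-bromo-4,5-bis(trimethylsilyloxy)cyclohexa-1,4-diene-1-carboxylate
Product: 6 methyl 2-bromo-4,5-bis(trimethylsilyloxy)benzoate
Conditions: DDQ (1.05 equiv), toluene, 0 °C to rt; filter off the hydroquinone, concentrate, use without chromatography
Reagents that add atoms: none
Why: Oxidative aromatisation of a 1,4-cyclohexadiene, in which the quinone abstracts hydride from a doubly allylic CH2 and the resulting arenium ion loses the proton of the other CH2, is driven by the gain of aromaticity and should leave the aryl silyl ethers and the C–Br bond untouched.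

Step 5
Reactants: 6 methyl 2-bromo-4,5-bis(trimethylsilyloxy)benzoate
Product: 8 methyl 2,3,6-tribromo-4,5-dihydroxybenzoate, via methyl 2-bromo-4,5-dihydroxybenzoate 7 (not isolated)
Conditions: Br2 (2.5 equiv), AcOH/H2O 95:5, rt then 45 °C; aq. NaHSO3 quench
Reagents that add atoms: bromine, BrBr
Why: The aryl trimethylsilyl ethers are hydrolysed in wet acetic acid as soon as HBr appears, and the freed catechol should undergo electrophilic aromatic bromination at C2 and C5, the only two unsubstituted ring carbons and each ortho to a hydroxyl, so that no regiochemical choice exists and the ester is unaffected.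

Step 6
Reactants: 8 methyl 2,3,6-tribromo-4,5-dihydroxybenzoate
Product: 10 2,3,6-tribromo-4,5-dihydroxybenzyl alcohol, via 2,3,6-tribromo-4,5-dihydroxybenzaldehyde 9 (not isolated)
Conditions: i-Bu2AlH (6 equiv), THF, −78 °C to 0 °C; cold 1 M HCl work-up
Reagents that add atoms: none
Why: Hydride reduction of an ester by an aluminium hydride, in which the first two equivalents deprotonate the catechol to an aluminium catecholate and further reagent, a Lewis acidic hydride donor that tolerates aryl bromides at low temperature, takes the carbonyl through the aldehyde to the primary alcohol.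

Step 7
Reactants: 10 2,3,6-tribromo-4,5-dihydroxybenzyl alcohol (2 molecules per molecule of product); 11 urea
Product: 13 N,N'-bis(2,3,6-tribromo-4,5-dihydroxybenzyl)urea (target), via N-(2,3,6-tribromo-4,5-dihydroxybenzyl)urea 12 (not isolated)
Conditions: 11 (0.5 equiv), p-TsOH·H2O (0.1 equiv), 1,4-dioxane, 80 °C
Reagents that add atoms: none
Why: Acid-catalysed N-benzylation of urea by a 4-hydroxybenzyl alcohol (the phenol–urea cocondensation reaction, akin to dixanthylurea formation) should proceed by loss of water to a benzylic cation stabilised by the para hydroxyl on C4, capture by a urea nitrogen and a second benzylation at the free NH2 of the monobenzylurea, while the fully substituted ring rules out C-benzylation of another arene.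

**Compound list**

1 | butane-2,3-dione (biacetyl) | CC(=O)C(C)=O | starting material
2 | 2,3-bis(trimethylsilyloxy)buta-1,3-diene | C=C(O[Si](C)(C)C)C(=C)O[Si](C)(C)C | intermediate
3 | methyl propiolate | C#CC(=O)OC | starting material
4 | methyl 3-bromopropiolate | COC(=O)C#CBr | intermediate
5 | methyl 2-bromo-4,5-bis(trimethylsilyloxy)cyclohexa-1,4-diene-1-carboxylate | COC(=O)C1=C(Br)CC(O[Si](C)(C)C)=C(O[Si](C)(C)C)C1 | intermediate
6 | methyl 2-bromo-4,5-bis(trimethylsilyloxy)benzoate | COC(=O)c1cc(O[Si](C)(C)C)c(O[Si](C)(C)C)cc1Br | intermediate
7 | methyl 2-bromo-4,5-dihydroxybenzoate | COC(=O)c1cc(O)c(O)cc1Br | intermediate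
8 | methyl 2,3,6-tribromo-4,5-dihydroxybenzoate | COC(=O)c1c(Br)c(O)c(O)c(Br)c1Br | intermediate
9 | 2,3,6-tribromo-4,5-dihydroxybenzaldehyde | O=Cc1c(Br)c(O)c(O)c(Br)c1Br | intermediate
10 | 2,3,6-tribromo-4,5-dihydroxybenzyl alcohol [3,4,6-tribromo-5-(hydroxymethyl)benzene-1,2-diol] | OCc1c(Br)c(O)c(O)c(Br)c1Br | intermediate
11 | urea | NC(N)=O | starting material
12 | N-(2,3,6-tribromo-4,5-dihydroxybenzyl)urea | NC(=O)NCc1c(Br)c(O)c(O)c(Br)c1Br | intermediate
13 | N,N'-bis(2,3,6-tribromo-4,5-dihydroxybenzyl)urea | O=C(NCc1c(Br)c(O)c(O)c(Br)c1Br)NCc1c(Br)c(O)c(O)c(Br)c1Br | target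

**Step count**

Total steps: 7. Longest linear sequence: 6 steps (step 1 or step 2, then steps 3 to 7).

**Steps most likely to fail**

Step 3 (cycloaddition). The bromoalkyne may oligomerise or lose bromine on heating, or the silyl enol ether may attack it in an ionic way (bromine or silyl transfer, conjugate addition) faster than the cycloaddition, and adventitious acid may hydrolyse the diene. The fallback keeps the [4+2] ring construction but brings in the C6 bromine by electrophilic substitution instead of through the dienophile. It sets out from 2 and 3 and comes back to the route at 8. Diene 2 and methyl propiolate 3, a thermally robust dienophile, are heated in toluene at 110 °C to give methyl 4,5-bis(trimethylsilyloxy)cyclohexa-1,4-diene-1-carboxylate F1. DDQ in toluene should aromatise it to methyl 3,4-bis(trimethylsilyloxy)benzoate F2. Br2 (3.5 equiv) in wet acetic acid then removes the silyl groups to give methyl 3,4-dihydroxybenzoate F3, which is not isolated and is brominated at all three open ring carbons (C2 and C5 ortho, C6 para to a hydroxyl) to give 8.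

Step 6 (ester reduction). The ester is flanked by two bromines and deactivated by the para aluminium phenoxide, so reduction may stall. Alternatively, the benzylic aluminium alkoxide may ionise to a para-quinone methide that takes up hydride, which would over-reduce the side chain to a methyl group. The fallback masks the catechol before the reduction so that no phenoxide is present. It sets out from 8 and comes back at 10. Ester 8 is ketalised with 2,2-dimethoxypropane and catalytic p-TsOH in refluxing benzene, with removal of methanol, to give methyl 4,6,7-tribromo-2,2-dimethyl-1,3-benzodioxole-5-carboxylate F4. Reduction with i-Bu2AlH (2.5 equiv) in CH2Cl2 at −78 °C to 0 °C should give (4,6,7-tribromo-2,2-dimethyl-1,3-benzodioxol-5-yl)methanol F5. Aqueous trifluoroacetic acid at rt then cleaves the acetonide to 10.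

Step 7 (urea condensation). Ionisation of the electron-poor, di-ortho-brominated benzylic alcohol may be slow, so the reaction may stop at the monobenzylurea 12. It may also divert to the dibenzyl ether or to O-alkylation of urea, or the same nitrogen may be benzylated twice. The fallback builds the urea from the benzylamine and a carbonyl donor instead of alkylating urea. It sets out from 10 and comes back at 13. HBr (33% in AcOH) converts 10 into 2,3,6-tribromo-4,5-dihydroxybenzyl bromide F6. NaN3 in DMF at rt gives 2,3,6-tribromo-4,5-dihydroxybenzyl azide F7. Staudinger reduction (PPh3, THF/H2O), which spares the aryl bromides, gives 2,3,6-tribromo-4,5-dihydroxybenzylamine F8. Two molecules of F8 are then joined with 1,1'-carbonyldiimidazole (0.5 equiv, DMF, rt) to give 13; the amine nitrogen should react ahead of the hindered, electron-poor phenols.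

**Further compounds**

F1 | step 3 | methyl 4,5-bis(trimethylsilyloxy)cyclohexa-1,4-diene-1-carboxylate | COC(=O)C1=CCC(O[Si](C)(C)C)=C(O[Si](C)(C)C)C1
F2 | step 3 | methyl 3,4-bis(trimethylsilyloxy)benzoate | COC(=O)c1ccc(O[Si](C)(C)C)c(O[Si](C)(C)C)c1
F3 | step 3 | methyl 3,4-dihydroxybenzoate | COC(=O)c1ccc(O)c(O)c1
F4 | step 6 | methyl 4,6,7-tribromo-2,2-dimethyl-1,3-benzodioxole-5-carboxylate | COC(=O)c1c(Br)c2OC(C)(C)Oc2c(Br)c1Br
F5 | step 6 | (4,6,7-tribromo-2,2-dimethyl-1,3-benzodioxol-5-yl)methanol | OCc1c(Br)c2OC(C)(C)Oc2c(Br)c1Br
F6 | step 7 | 2,3,6-tribromo-4,5-dihydroxybenzyl bromide | BrCc1c(Br)c(O)c(O)c(Br)c1Br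
F7 | step 7 | 2,3,6-tribromo-4,5-dihydroxybenzyl azide | [N-]=[N+]=NCc1c(Br)c(O)c(O)c(Br)c1Br
F8 | step 7 | 2,3,6-tribromo-4,5-dihydroxybenzylamine | NCc1c(Br)c(O)c(O)c(Br)c1Br
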